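## Retrosynthetic overview

1. With labdane numbering (C1–C20), the target is unmasked last from enal 29. Its seven-membered ring C11–O–O–C15–C14–C13=C12 is closed by ring-closing metathesis at C12=C13 of peroxyacetal 26, made from allylic hydroperoxide 19 and acetal 25.
2. The C11–OOH centre of 19 comes from a Schenck ene reaction of singlet oxygen on a (Z)-propenyl group at C9. The 7α-OH/8(17)-ene unit comes from (−)-drimenol 13 by α-epoxidation and epoxide-to-allylic-alcohol isomerisation.
3. Drimenol 13 comes from bicyclic enone 9 (C9 ketone) by methylenation, α-face hydroboration (sets C9) and desulfonylation.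
4. Ring A of 9 is closed at C3–C4 by a hydrogen-atom-transfer radical cyclisation of 8. The enabling feature is that the gem-dimethyl quaternary carbon C4 of ring A sits next to ring-fusion carbon C5, so it is a masked isopropenyl group on C5, and ring B with that group and the C17 methyl on C8 is (R)-carvone. C10 is set by two enolate alkylations (methyl, then the C1–C3 arm).
5. Order of ring formation: ring B (from carvone), ring A (step 5), dioxepene ring (step 18).

Key step: step 5

Remark: the hemiperacetal carbon C15 is taken to be configurationally labile (ring–chain tautomerism) and the (15S) epimer is assumed to be the thermodynamically preferred one; the C2 sulfone and C15 methyl-acetal centres of intermediates are carried as epimer mixtures because both are later removed or equilibrated.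

## Route

Step 1
Reactants: 1 phenyl vinyl sulfone
Product: 2 2-(phenylsulfonyl)prop-2-en-1-ol
Conditions: HCHO (37% aq.), DABCO (cat.), THF, rt
Reagents that add atoms: formaldehyde, C=O
Why: Morita–Baylis–Hillman-type hydroxymethylation, in which DABCO adds to the vinyl sulfone, the α-sulfonyl carbanion adds to formaldehyde and DABCO is expelled; no stereocentre is formed.

Step 2
Reactants: 2 2-(phenylsulfonyl)prop-2-en-1-ol
Product: 3 2-(phenylsulfonyl)allyl bromide
Conditions: PBr3, Et2O, 0 °C
Reagents that add atoms: phosphorus tribromide, BrP(Br)Br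
Why: Bromination of a primary allylic alcohol through its phosphite ester; direct and allylic displacement give the same bromide, so only one product can form.

Step 3
Reactants: 4 (R)-(−)-carvone
Product: 6 trans-6-methylcarvone (methyl trans to isopropenyl; the cis epimer reacts alike), via lithium dienolate of carvone 5 (not isolated)
Conditions: LiN(iPr)2 (LDA), THF, −78 °C; then MeI, −78 to 0 °C
Reagents that add atoms: iodomethane, CI
Why: Kinetic α'-deprotonation of the enone gives the cross-conjugated lithium enolate, which is C-methylated at C10; the new centre need not be controlled because it is planarised again in step 4.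

Step 4
Reactants: 6 trans-6-methylcarvone; 3 2-(phenylsulfonyl)allyl bromide
Product: 8 (5S,6S)-2,6-dimethyl-6-[2-(phenylsulfonyl)prop-2-en-1-yl]-5-(prop-1-en-2-yl)cyclohex-2-en-1-one, via lithium enolate of 6-methylcarvone 7 (not isolated)
Conditions: LiN(iPr)2 (LDA), THF, −78 °C; then 3, −78 to 0 °C
Reagents that add atoms: none
Why: Enolate alkylation with a reactive allylic bromide; the electrophile should enter anti to the neighbouring C5 isopropenyl group, which places the C1–C3 arm trans to it and the C10 methyl cis, as is usual for 6-alkylcarvone enolates.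

Step 5
Reactants: 8 (5S,6S)-2,6-dimethyl-6-[2-(phenylsulfonyl)prop-2-en-1-yl]-5-(prop-1-en-2-yl)cyclohex-2-en-1-one
Product: 9 (4aS,8aS)-2,5,5,8a-tetramethyl-7-(phenylsulfonyl)-4a,5,6,7,8,8a-hexahydronaphthalen-1(4H)-one
Conditions: Fe(acac)3 (cat.), PhSiH3, EtOH/HOCH2CH2OH, 60 °C
Reagents that add atoms: none
Why: An iron hydride formed from Fe(acac)3 and PhSiH3 should transfer a hydrogen atom in the Markovnikov sense to the electron-rich isopropenyl group, giving the nucleophilic tertiary C4 radical, which adds to the unsubstituted β-carbon C3 of the vinyl sulfone; the α-sulfonyl radical is then reduced and protonated. The closest known reaction type is the iron-mediated reductive olefin coupling (metal-hydride hydrogen-atom-transfer Giese addition) of 1,1-disubstituted alkenes with vinyl sulfones, used here intramolecularly. Ring A closes in the 6-endo-trig mode, favoured over 5-exo both by the polarity of the acceptor (attack β to sulfur) and by the substituent on the internal alkene carbon. No stereocentre of the target is created: the trans ring fusion follows from the trans-diequatorial placement of the C4 radical (on C5) and the C1–C3 arm (on C10) fixed in step 4, and the C2 sulfonyl centre is lost in step 8. The step needs hydrogen-atom transfer to the isopropenyl group in the presence of the enone and the vinyl sulfone; the preference of the iron hydride for electron-rich 1,1-disubstituted alkenes should secure this, and the radical cannot reach the ring-B enone without forming a four-membered ring.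

Step 6
Reactants: 9 (4aS,8aS)-2,5,5,8a-tetramethyl-7-(phenylsulfonyl)-4a,5,6,7,8,8a-hexahydronaphthalen-1(4H)-one
Product: 10 2-(phenylsulfonyl)drima-7,9(11)-diene
Conditions: Zn, CH2Br2, TiCl4, THF/CH2Cl2, 0 °C to rt
Reagents that add atoms: dibromomethane, BrCBr
Why: Takai–Lombardo methylenation, whose non-basic zinc–titanium methylene reagent should add 1,2 to the hindered cross-conjugated C9 ketone without deprotonating the sulfone.

Step 7
Reactants: 10 2-(phenylsulfonyl)drima-7,9(11)-diene
Product: 12 2-(phenylsulfonyl)drim-7-en-11-ol, via B-alkyl-9-BBN adduct 11 (not isolated)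
Conditions: 9-BBN, THF, 0 °C to rt; then NaOH, H2O2 (aq.), 0 °C
Reagents that add atoms: hydrogen peroxide, OO
Why: Hydroboration–oxidation, in which boron goes to the unhindered terminus C11 and hydrogen is delivered to C9 from the α face because the β face is blocked by the axial C10 methyl, setting C9 (9α-H, equatorial CH2OH).

Step 8
Reactants: 12 2-(phenylsulfonyl)drim-7-en-11-ol
Product: 13 (−)-drimenol
Conditions: Na(Hg) (6%), Na2HPO4, MeOH/THF, −20 °C to rt
Reagents that add atoms: none
Why: Reductive desulfonylation by electron transfer from sodium amalgam removes the activating group of the key step, leaving the isolated trisubstituted alkene and the alcohol untouched.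

Step 9
Reactants: 13 (−)-drimenol
Product: 14 7α,8α-epoxydriman-11-ol
Conditions: mCPBA, NaHCO3, CH2Cl2, 0 °C
Reagents that add atoms: 3-chloroperoxybenzoic acid, O=C(OO)c1cccc(Cl)c1
Why: Prilezhaev epoxidation of the C7=C8 alkene from the α face, the β face being shielded by the axial C10 methyl and the C9 hydroxymethyl group, which sets the C7–O bond α.

Step 10
Reactants: 14 7α,8α-epoxydriman-11-ol
Product: 15 7α-hydroxyalbicanol
Conditions: Al(OiPr)3, toluene, reflux
Reagents that add atoms: none
Why: Aluminium-alkoxide-mediated isomerisation of a trisubstituted epoxide to an allylic alcohol by syn β-elimination of the least hindered hydrogen (C17 methyl), which cleaves the tertiary C8–O bond and leaves the 7α C–O bond intact.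

Step 11
Reactants: 15 7α-hydroxyalbicanol
Product: 16 7α-hydroxyalbicanal
Conditions: TEMPO (cat.), PhI(OAc)2, CH2Cl2, 0 °C to rt
Reagents that add atoms: none
Why: Oxoammonium (TEMPO) oxidation, selective for the primary over the hindered axial secondary alcohol and non-basic, so the β,γ-unsaturated aldehyde should neither epimerise at C9 nor move into conjugation.

Step 12
Reactants: 16 7α-hydroxyalbicanal
Product: 17 (Z)-14,15,16-trinorlabda-8(17),11-dien-7α-ol
Conditions: EtPPh3Br, KN(SiMe3)2 (KHMDS), THF, −78 °C to rt (excess ylide, aldehyde added last)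
Reagents that add atoms: ethyltriphenylphosphonium bromide, CC[P+](c1ccccc1)(c1ccccc1)c1ccccc1.[Br-]
Why: Salt-free Wittig olefination with a non-stabilised ylide should give the (Z)-propenyl group under kinetic control, the extra ylide covering the free hydroxyl.

Step 13
Reactants: 17 (Z)-14,15,16-trinorlabda-8(17),11-dien-7α-ol
Product: 18 7α-(tert-butyldimethylsilyloxy)-(Z)-14,15,16-trinorlabda-8(17),11-diene
Conditions: TBSOTf, 2,6-lutidine, CH2Cl2, −78 to 0 °C
Reagents that add atoms: tert-butyldimethylsilyl trifluoromethanesulfonate, CC(C)(C)[Si](C)(C)OS(=O)(=O)C(F)(F)F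
Why: Silylation of the hindered axial allylic alcohol with a silyl triflate; the bulky α-axial silyl ether also shields the α face of the C8(17) alkene for the next step.

Step 14
Reactants: 18 7α-(tert-butyldimethylsilyloxy)-(Z)-14,15,16-trinorlabda-8(17),11-diene
Product: 19 (11S)-7α-(tert-butyldimethylsilyloxy)-14,15,16-trinorlabda-8(17),12-dien-11-yl hydroperoxide
Conditions: O2, hν (visible), tetraphenylporphyrin (cat.), CH2Cl2, −20 °C
Reagents that add atoms: dioxygen, O=O
Why: Schenck ene reaction in which oxygen adds at C11 and hydrogen is taken from the terminal methyl, because A(1,3) strain in the (Z)-alkene holds the C9–H in the alkene plane; attack anti to the quaternary C10 on that conformer should give the (11S) hydroperoxide.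

Step 15
Reactants: 20 3-chloro-2-(chloromethyl)prop-1-ene (excess); 21 4-methoxybenzyl alcohol
Product: 23 1-({[2-(chloromethyl)prop-2-en-1-yl]oxy}methyl)-4-methoxybenzene, via sodium 4-methoxybenzyl oxide 22 (not isolated)
Conditions: NaH, THF/DMF, 0 °C to rt
Reagents that add atoms: none
Why: Williamson ether synthesis on a reactive allylic chloride, with excess dichloride to suppress double substitution.

Step 16
Reactants: 23 1-({[2-(chloromethyl)prop-2-en-1-yl]oxy}methyl)-4-methoxybenzene
Product: 25 1-({[2-(2,2-dimethoxyethyl)prop-2-en-1-yl]oxy}methyl)-4-methoxybenzene, via allylic Grignard reagent 24 (not isolated)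
Conditions: Mg, THF, 0 °C; then HC(OMe)3, reflux
Reagents that add atoms: trimethyl orthoformate, COC(OC)OC
Why: Bodroux–Chichibabin reaction of an allylic Grignard reagent with an orthoformate; the two allyl termini of 24 are equivalent, so only one acetal can form.

Step 17
Reactants: 19 (11S)-7α-(tert-butyldimethylsilyloxy)-14,15,16-trinorlabda-8(17),12-dien-11-yl hydroperoxide; 25 1-({[2-(2,2-dimethoxyethyl)prop-2-en-1-yl]oxy}methyl)-4-methoxybenzene
Product: 26 acyclic C11–O–O–C15 methyl peroxyacetal
Conditions: PPTS (cat.), 4 Å molecular sieves, CH2Cl2, 0 °C to rt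
Reagents that add atoms: none
Why: Acid-catalysed transperoxyacetalisation, in which the hydroperoxide traps the oxocarbenium ion of the dimethyl acetal and the sieves remove methanol; C11 is untouched and the C15 epimers converge later.

Step 18
Reactants: 26 acyclic C11–O–O–C15 methyl peroxyacetal
Product: 27 3-methoxy-1,2-dioxep-5-ene (C16 4-methoxybenzyl ether)
Conditions: second-generation Grubbs catalyst (cat.), CH2Cl2 (dilute), 40 °C
Reagents that add atoms: none
Why: Ring-closing metathesis of a dialkyl peroxide between the C12 vinyl group and the C13 1,1-disubstituted alkene; the seven-membered ring forces C11 and C14 cis on C12=C13, which is the enal geometry of the target, and the hindered C8(17) alkene should not take part.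

Step 19
Reactants: 27 3-methoxy-1,2-dioxep-5-ene (C16 4-methoxybenzyl ether)
Product: 28 C16 allylic alcohol
Conditions: DDQ, CH2Cl2/pH 7 buffer, 0 °C
Reagents that add atoms: none
Why: Oxidative cleavage of the 4-methoxybenzyl ether by hydride abstraction under neutral buffered conditions, which peroxide, acetal and silyl ether should tolerate.

Step 20
Reactants: 28 C16 allylic alcohol
Product: 29 C16 enal
Conditions: MnO2, CH2Cl2, rt
Reagents that add atoms: none
Why: Heterogeneous MnO2 oxidation of the primary allylic alcohol to the conjugated aldehyde, with the ring-fixed alkene geometry retained.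

Step 21
Reactants: 29 C16 enal
Product: 31 target CNP0269954.1, via 7-hydroxy methyl peroxyacetal 30 (not isolated)
Conditions: HF (48% aq.), MeCN, 0 °C to rt
Reagents that add atoms: water, O
Why: Acid/fluoride cleavage of the silyl ether followed by acid hydrolysis of the methyl peroxyacetal; C15 should settle to the assumed thermodynamic (15S) hemiperacetal through ring–chain equilibration.

## Compound list

1 | phenyl vinyl sulfone | C=CS(=O)(=O)c1ccccc1 | starting material
2 | 2-(phenylsulfonyl)prop-2-en-1-ol | C=C(CO)S(=O)(=O)c1ccccc1 | intermediate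
3 | 2-(phenylsulfonyl)allyl bromide, [(3-bromoprop-1-en-2-yl)sulfonyl]benzene | C=C(CBr)S(=O)(=O)c1ccccc1 | intermediate
4 | (R)-(−)-carvone | CC1=CC[C@@H](C(C)=C)CC1=O | starting material
5 | lithium dienolate of carvone (not isolated) | CC1=CC[C@@H](C(C)=C)C=C1O[Li] | intermediate
6 | trans-6-methylcarvone, (5R,6S)-2,6-dimethyl-5-(prop-1-en-2-yl)cyclohex-2-en-1-one | CC1=CC[C@@H](C(C)=C)[C@H](C)C1=O | intermediate
7 | lithium enolate of 6-methylcarvone (not isolated) | CC1=CC[C@@H](C(C)=C)C(C)=C1O[Li] | intermediate
8 | (5S,6S)-2,6-dimethyl-6-[2-(phenylsulfonyl)prop-2-en-1-yl]-5-(prop-1-en-2-yl)cyclohex-2-en-1-one (C10 methyl cis to the isopropenyl group) | CC1=CC[C@@H](C(C)=C)[C@](C)(CC(=C)S(=O)(=O)c2ccccc2)C1=O | intermediate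
9 | (4aS,8aS)-2,5,5,8a-tetramethyl-7-(phenylsulfonyl)-4a,5,6,7,8,8a-hexahydronaphthalen-1(4H)-one (trans-fused; C2 epimers) | CC1=CC[C@H]2C(C)(C)CC(S(=O)(=O)c3ccccc3)C[C@]2(C)C1=O | intermediate
10 | 2-(phenylsulfonyl)drima-7,9(11)-diene (C2 epimers) | CC1=CC[C@H]2C(C)(C)CC(S(=O)(=O)c3ccccc3)C[C@]2(C)C1=C | intermediate
11 | B-[2-(phenylsulfonyl)drim-7-en-11-yl]-9-borabicyclo[3.3.1]nonane (not isolated) | CC1=CC[C@H]2C(C)(C)CC(S(=O)(=O)c3ccccc3)C[C@]2(C)[C@H]1CB4C5CCCC4CCC5 | intermediate
12 | 2-(phenylsulfonyl)drim-7-en-11-ol (9α-H; C2 epimers) | CC1=CC[C@H]2C(C)(C)CC(S(=O)(=O)c3ccccc3)C[C@]2(C)[C@H]1CO | intermediate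
13 | (−)-drimenol, (5S,9S,10S)-drim-7-en-11-ol | CC1=CC[C@H]2C(C)(C)CCC[C@]2(C)[C@H]1CO | intermediate
14 | 7α,8α-epoxydriman-11-ol | C[C@@]12O[C@@H]1C[C@H]3C(C)(C)CCC[C@]3(C)[C@H]2CO | intermediate
15 | 7α-hydroxyalbicanol, drim-8(12)-ene-7α,11-diol | C=C1[C@H](O)C[C@H]2C(C)(C)CCC[C@]2(C)[C@H]1CO | intermediate
16 | 7α-hydroxyalbicanal, 7α-hydroxydrim-8(12)-en-11-al | C=C1[C@H](O)C[C@H]2C(C)(C)CCC[C@]2(C)[C@H]1C=O | intermediate
17 | (Z)-14,15,16-trinorlabda-8(17),11-dien-7α-ol | C=C1[C@H](O)C[C@H]2C(C)(C)CCC[C@]2(C)[C@H]1/C=C\C | intermediate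
18 | 7α-(tert-butyldimethylsilyloxy)-(Z)-14,15,16-trinorlabda-8(17),11-diene | C=C1[C@H](O[Si](C)(C)C(C)(C)C)C[C@H]2C(C)(C)CCC[C@]2(C)[C@H]1/C=C\C | intermediate
19 | (11S)-7α-(tert-butyldimethylsilyloxy)-14,15,16-trinorlabda-8(17),12-dien-11-yl hydroperoxide | C=C1[C@H](O[Si](C)(C)C(C)(C)C)C[C@H]2C(C)(C)CCC[C@]2(C)[C@H]1[C@@H](OO)C=C | intermediate
20 | 3-chloro-2-(chloromethyl)prop-1-ene | C=C(CCl)CCl | starting material
21 | 4-methoxybenzyl alcohol | COc1ccc(CO)cc1 | starting material
22 | sodium 4-methoxybenzyl oxide (not isolated) | COc1ccc(C[O-])cc1.[Na+] | intermediate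
23 | 1-({[2-(chloromethyl)prop-2-en-1-yl]oxy}methyl)-4-methoxybenzene | C=C(CCl)COCc1ccc(OC)cc1 | intermediate
24 | {2-[(4-methoxybenzyloxy)methyl]prop-2-en-1-yl}magnesium chloride (not isolated) | C=C(C[Mg]Cl)COCc1ccc(OC)cc1 | intermediate
25 | 1-({[2-(2,2-dimethoxyethyl)prop-2-en-1-yl]oxy}methyl)-4-methoxybenzene (C13–C16 fragment) | C=C(COCc1ccc(OC)cc1)CC(OC)OC | intermediate
26 | acyclic mixed peroxyacetal: (11S)-C11–O–O–C15H(OMe)–C14H2–C13(=CH2)–C16H2–O-(4-methoxybenzyl), 7α-OTBS, C12 vinyl (C15 epimers) | C=C1[C@H](O[Si](C)(C)C(C)(C)C)C[C@H]2C(C)(C)CCC[C@]2(C)[C@H]1[C@@H](OOC(OC)CC(=C)COCc3ccc(OC)cc3)C=C | intermediate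
27 | (11S)-3-methoxy-5-[(4-methoxybenzyloxy)methyl]-1,2-dioxep-5-ene carrying the 7α-OTBS decalin at C11 (C15 epimers) | C=C1[C@H](O[Si](C)(C)C(C)(C)C)C[C@H]2C(C)(C)CCC[C@]2(C)[C@H]1[C@@H]1C=C(COCc3ccc(OC)cc3)CC(OC)OO1 | intermediate
28 | C16 allylic alcohol of the dioxepene (7α-OTBS, C15–OMe) | C=C1[C@H](O[Si](C)(C)C(C)(C)C)C[C@H]2C(C)(C)CCC[C@]2(C)[C@H]1[C@@H]1C=C(CO)CC(OC)OO1 | intermediate
29 | C16 enal of the dioxepene (7α-OTBS, C15–OMe) | C=C1[C@H](O[Si](C)(C)C(C)(C)C)C[C@H]2C(C)(C)CCC[C@]2(C)[C@H]1[C@@H]1C=C(C=O)CC(OC)OO1 | intermediate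
30 | 7α-hydroxy enal with C15 methyl peroxyacetal (not isolated) | C=C1[C@H](O)C[C@H]2C(C)(C)CCC[C@]2(C)[C@H]1[C@@H]1C=C(C=O)CC(OC)OO1 | intermediate
31 | CNP0269954.1, (5S,7R,9R,10S,11S,15S)-11,15-epidioxy-7,15-dihydroxylabda-8(17),12-dien-16-al | C=C1[C@H](O)C[C@H]2C(C)(C)CCC[C@]2(C)[C@H]1[C@@H]1C=C(C=O)C[C@@H](O)OO1 | target

## Step count and risks

Total step count: 21 (steps 1–21).
Longest linear sequence: 18 steps, from phenyl vinyl sulfone 1 to target 31 (steps 1, 2, 4–14 and 17–21). Step 3 and steps 15–16 are side branches that join at steps 4 and 17.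

**Step 14 (Schenck ene reaction).** The cis-disubstituted side-chain alkene reacts slowly with singlet oxygen, so ene reaction at the C8(17) alkene may compete, and discrimination between the two faces at C11 may be insufficient. Fallback, from 16 back to 19, by metallo-ene photooxygenation of an allylstannane: 16 would be silylated (TBSOTf, 2,6-lutidine) to the 7α-silyloxy aldehyde F1. Wittig olefination of F1 with [2-(tributylstannyl)ethylidene]triphenylphosphorane should give the (Z)-allylstannane F2. Allylstannanes take up singlet oxygen far faster than simple alkenes, by tin transfer with allylic transposition. Photooxygenation at −78 °C and hydrolysis of the peroxystannane should therefore give 19 without touching the C8(17) alkene, and the lower temperature should sharpen facial discrimination.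

**Step 18 (ring-closing metathesis).** The ruthenium alkylidene may be consumed by the allylic peroxide, or the hindered 1,1-disubstituted alkene may engage too slowly, so that oligomers form instead of the seven-membered ring. Fallback, from 19 back to 27, closing the ring at the peroxyacetal C–O bond instead of at the alkene: 19 would be capped with 2-methoxypropene and PPTS as the 2-methoxyprop-2-yl peroxide F3. Cross-metathesis of F3 with excess 25 (second-generation Hoveyda–Grubbs catalyst) should give the trisubstituted alkene F4 together with its geometric isomer. On treatment with PPTS in CH2Cl2, only F4, in which C11 and C14 are cis, can close by intramolecular transperoxyacetalisation to 27; the other isomer would be separated.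

**Step 21 (final unmasking).** Aqueous acid may trigger heterolytic (Hock-type) fragmentation of the allylic peroxide or ionisation of the C7 allylic alcohol before the methyl peroxyacetal is hydrolysed. Fallback, from 25 and 19 back to 31, using an oxidatively removable acetal at C15: 25 would be trans-acetalised with 21 (PPTS, toluene) to the bis(4-methoxybenzyl) acetal F5. Exchange with 19 should give peroxyacetal F6, and ring-closing metathesis the dioxepene F7. DDQ would then remove both 4-methoxybenzyl groups to give the hydroxy hemiperacetal F8, and MnO2 would oxidise it to the enal F9. Buffered HF·pyridine then only has to cleave the silyl ether to reach 31, so the peroxide never meets aqueous mineral acid.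

Further compounds
F1 | step 14 | 7α-(tert-butyldimethylsilyloxy)albicanal | C=C1[C@H](O[Si](C)(C)C(C)(C)C)C[C@H]2C(C)(C)CCC[C@]2(C)[C@H]1C=O
F2 | step 14 | (Z)-allylstannane: 7α-(tert-butyldimethylsilyloxy)-13-(tributylstannyl)-14,15,16-trinorlabda-8(17),11-diene | C=C1[C@H](O[Si](C)(C)C(C)(C)C)C[C@H]2C(C)(C)CCC[C@]2(C)[C@H]1/C=C\C[Sn](CCCC)(CCCC)CCCC
F3 | step 18 | 2-methoxyprop-2-yl peroxide of 19 | C=C1[C@H](O[Si](C)(C)C(C)(C)C)C[C@H]2C(C)(C)CCC[C@]2(C)[C@H]1[C@@H](OOC(C)(C)OC)C=C
F4 | step 18 | cross-metathesis product with C11 and C14 cis on C12=C13 (C15 dimethyl acetal, C16 4-methoxybenzyl ether) | C=C1[C@H](O[Si](C)(C)C(C)(C)C)C[C@H]2C(C)(C)CCC[C@]2(C)[C@H]1[C@@H](OOC(C)(C)OC)/C=C(\CC(OC)OC)COCc3ccc(OC)cc3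
F5 | step 21 | bis(4-methoxybenzyl) acetal analogue of 25 | C=C(COCc1ccc(OC)cc1)CC(OCc1ccc(OC)cc1)OCc1ccc(OC)cc1
F6 | step 21 | acyclic 4-methoxybenzyl peroxyacetal (analogue of 26; C15 epimers) | C=C1[C@H](O[Si](C)(C)C(C)(C)C)C[C@H]2C(C)(C)CCC[C@]2(C)[C@H]1[C@@H](OOC(OCc3ccc(OC)cc3)CC(=C)COCc3ccc(OC)cc3)C=C
F7 | step 21 | 3-(4-methoxybenzyloxy)-1,2-dioxep-5-ene (analogue of 27; C15 epimers) | C=C1[C@H](O[Si](C)(C)C(C)(C)C)C[C@H]2C(C)(C)CCC[C@]2(C)[C@H]1[C@@H]1C=C(COCc3ccc(OC)cc3)CC(OCc3ccc(OC)cc3)OO1
F8 | step 21 | 7α-silyloxy hemiperacetal with C16 allylic alcohol | C=C1[C@H](O[Si](C)(C)C(C)(C)C)C[C@H]2C(C)(C)CCC[C@]2(C)[C@H]1[C@@H]1C=C(CO)C[C@@H](O)OO1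
F9 | step 21 | 7α-silyloxy hemiperacetal enal (7-O-silyl ether of 31) | C=C1[C@H](O[Si](C)(C)C(C)(C)C)C[C@H]2C(C)(C)CCC[C@]2(C)[C@H]1[C@@H]1C=C(C=O)C[C@@H](O)OO1
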